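**Plan**

1. Target: (3S,5S)-5-hydroxy-1,7-bis(4-hydroxy-3-methoxyphenyl)heptan-3-yl acetate (chain C-1 to C-7, OAc on C-3, OH on C-5, guaiacyl ring A on C-1, ring B on C-7). It is the monoacetate of a C2-symmetric anti-1,3-diol, so acetyl migration between O-3 and O-5 is degenerate.
2. Retrosynthetic cuts, in order: the two O-benzyl bonds; the C-5–H bond together with the acetyl–O-3 bond (back to a C-5 ketone with free O-3–H); the O-3–Si bond; the C-7–ring B bond (back to a cyclopropanol made of C-5, C-6, C-7 plus an aryl bromide); the cyclopropane bonds C-5–C-6 and C-5–C-7 (back to a C-5 methyl ester); the C-3–H bond; the C-1–C-2 bond.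
3. Forward: the ring A benzylic chloride and the acetoacetate dianion give C-1 to C-5. C-3 is reduced and silylated, and the C-5 ester is turned into the cyclopropanol with EtMgBr (which supplies C-6 and C-7). Ring B is joined to C-7 with ring opening to the C-5 ketone; desilylation, anti reduction with acetyl transfer, and hydrogenolysis finish the route.
4. Enabling feature: C-7 is β to the oxygen-bearing C-5 (O–C-5–C-6–C-7), so C-5/C-6/C-7 can be carried as a strained hydroxycyclopropane. Its opening makes C-7 a nucleophile (homoenolate, reversed polarity) toward ring B, used as its bromide at the ring carbon para to the protected phenol, and returns C-5 as the ketone that the last stereocentre needs.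
5. Stereochemistry: C-3 (S) from (S)-BINAP–ruthenium hydrogenation of the β-keto ester. C-5 (S) from 1,3-anti intramolecular hydride delivery in the Evans–Tishchenko step, which also places the acetate on O-3.

Key step: step 5

Remark: benzyl is used on both phenols because the final hydrogenolysis is neutral and leaves the acetate in place; the two benzyl-protected guaiacol building blocks (the benzylic chloride and the aryl bromide) are taken as commercial.

**Route**

Step 1
Reactants: 1 methyl acetoacetate; 2 4-(benzyloxy)-3-methoxybenzyl chloride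
Product: 4 methyl 5-[4-(benzyloxy)-3-methoxyphenyl]-3-oxopentanoate, via methyl acetoacetate dianion 3 (not isolated)
Conditions: NaH, THF, 0 °C; n-BuLi, 0 °C; then 2, 0 °C to rt; 1 M HCl work-up
Reagents that add atoms: none
Why: γ-selective alkylation of the acetoacetate dianion (Huckin–Weiler alkylation), in which the terminal carbanion is the more nucleophilic site and should attack the reactive benzylic chloride to form the C-1–C-2 bond without touching the benzyl ether.

Step 2
Reactants: 4 methyl 5-[4-(benzyloxy)-3-methoxyphenyl]-3-oxopentanoate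
Product: 5 methyl (3S)-5-[4-(benzyloxy)-3-methoxyphenyl]-3-hydroxypentanoate
Conditions: [RuCl(p-cymene)((S)-BINAP)]Cl (0.5 mol %), H2 (10 atm), MeOH, 50 °C
Reagents that add atoms: none
Why: Noyori asymmetric hydrogenation of a β-keto ester, in which the ester carbonyl chelates ruthenium and the (S)-BINAP ligand should direct hydride to one face of the ketone to set C-3 as (S), while the benzyl ether and the arene are inert to this homogeneous catalyst.

Step 3
Reactants: 5 methyl (3S)-5-[4-(benzyloxy)-3-methoxyphenyl]-3-hydroxypentanoate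
Product: 6 methyl (3S)-5-[4-(benzyloxy)-3-methoxyphenyl]-3-[(tert-butyldimethylsilyl)oxy]pentanoate
Conditions: TBSCl, imidazole, DMF, rt
Reagents that add atoms: tert-butyldimethylsilyl chloride, CC(C)(C)[Si](C)(C)Cl
Why: standard imidazole-promoted silylation of a secondary alcohol, masking O-3 against the Grignard and palladium steps.

Step 4
Reactants: 6 methyl (3S)-5-[4-(benzyloxy)-3-methoxyphenyl]-3-[(tert-butyldimethylsilyl)oxy]pentanoate
Product: 7 1-[(2S)-4-[4-(benzyloxy)-3-methoxyphenyl]-2-[(tert-butyldimethylsilyl)oxy]butyl]cyclopropan-1-ol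
Conditions: Ti(OiPr)4 (0.3 equiv), EtMgBr (3 equiv, slow addition), THF, 0 °C to rt; aq. NH4Cl
Reagents that add atoms: ethylmagnesium bromide, CC[Mg]Br
Why: Kulinkovich cyclopropanation, in which the titanacyclopropane formed from Ti(OiPr)4 and EtMgBr acts as a 1,2-dicarbanion that adds twice to the ester carbonyl to give the 1-substituted cyclopropanol (C-5, C-6, C-7), leaving the silyl ether, the benzyl ether and the remote C-3 stereocentre untouched.

Step 5
Reactants: 7 1-[(2S)-4-[4-(benzyloxy)-3-methoxyphenyl]-2-[(tert-butyldimethylsilyl)oxy]butyl]cyclopropan-1-ol; 8 1-(benzyloxy)-4-bromo-2-methoxybenzene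
Product: 10 (5S)-1,7-bis[4-(benzyloxy)-3-methoxyphenyl]-5-[(tert-butyldimethylsilyl)oxy]heptan-3-one, via palladium homoenolate 9 (not isolated)
Conditions: Pd(OAc)2 (5 mol %), XPhos (10 mol %), Cs2CO3 (2 equiv), toluene, 80 °C
Reagents that add atoms: none
Why: Zerovalent palladium formed in situ inserts into the C–Br bond of 8, the carbonate-generated cyclopropoxide of 7 displaces bromide on divalent palladium, and strain-driven β-carbon elimination cleaves the C-5–C-7 bond to give the palladium homoenolate 9, from which C(sp2)–C(sp3) reductive elimination forms the C-7–ring B bond and leaves C-5 as the ketone. The closest known reaction type is the palladium-catalysed ring-opening cross-coupling of 1-alkylcyclopropanols with aryl bromides to give β-aryl ketones. No ring is closed (the three-membered ring is opened, and because C-6 and C-7 are equivalent ring methylenes there is no regiochemical question) and no new stereocentre is formed; the C-3 stereocentre is β, not α, to the new carbonyl and cannot epimerise. The selectivity needed is reductive elimination over β-hydride elimination of 9 (which would give the vinyl ketone and reduced arene), and the bulky, electron-rich biaryl phosphine XPhos should secure it by accelerating reductive elimination. Base-induced loss of silanol from the β-silyloxy ketone should be held back by the heterogeneous carbonate in toluene and the poor leaving-group ability of the silyloxy group.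

Step 6
Reactants: 10 (5S)-1,7-bis[4-(benzyloxy)-3-methoxyphenyl]-5-[(tert-butyldimethylsilyl)oxy]heptan-3-one
Product: 11 (5S)-1,7-bis[4-(benzyloxy)-3-methoxyphenyl]-5-hydroxyheptan-3-one
Conditions: 48 % aq. HF, MeCN, 0 °C to rt
Reagents that add atoms: none
Why: acidic fluoride cleavage of a secondary silyl ether under essentially non-basic conditions, which should release the β-hydroxy ketone without retro-aldol cleavage or dehydration and leave the benzyl ethers intact.

Step 7
Reactants: 11 (5S)-1,7-bis[4-(benzyloxy)-3-methoxyphenyl]-5-hydroxyheptan-3-one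
Product: 13 (3S,5S)-1,7-bis[4-(benzyloxy)-3-methoxyphenyl]-5-hydroxyheptan-3-yl acetate, via samarium-bound acetaldehyde hemiacetal 12 (not isolated)
Conditions: SmI2 (0.3 equiv), MeCHO (5 equiv), THF, −10 °C
Reagents that add atoms: acetaldehyde, CC=O
Why: Evans–Tishchenko reduction, in which the hemiacetal 12 formed at O-3, held on trivalent samarium together with the ketone oxygen, transfers its hydride intramolecularly to the ketone carbon through a chair-like six-membered transition state with both chains equatorial, which should set the new carbinol centre (C-5 of the target) as (S) (1,3-anti) and leave the acetyl group on O-3 in the same operation.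

Step 8
Reactants: 13 (3S,5S)-1,7-bis[4-(benzyloxy)-3-methoxyphenyl]-5-hydroxyheptan-3-yl acetate
Product: 14 (3S,5S)-5-hydroxy-1,7-bis(4-hydroxy-3-methoxyphenyl)heptan-3-yl acetate
Conditions: H2 (1 atm), 10 % Pd/C, EtOAc, rt
Reagents that add atoms: none
Why: hydrogenolysis of the two benzyl aryl ethers on palladium under neutral conditions, which the acetate, the secondary alcohol and both stereocentres should survive.

**Compound list**

1 | methyl acetoacetate (methyl 3-oxobutanoate) | CC(=O)CC(=O)OC | starting material
2 | 4-(benzyloxy)-3-methoxybenzyl chloride [1-(benzyloxy)-4-(chloromethyl)-2-methoxybenzene] | COc1cc(CCl)ccc1OCc1ccccc1 | starting material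
3 | methyl acetoacetate dianion, sodium lithium salt (not isolated) | [Na+].[Li+].[CH2-]C(=O)[CH-]C(=O)OC | intermediate
4 | methyl 5-[4-(benzyloxy)-3-methoxyphenyl]-3-oxopentanoate | COC(=O)CC(=O)CCc1ccc(OCc2ccccc2)c(OC)c1 | intermediate
5 | methyl (3S)-5-[4-(benzyloxy)-3-methoxyphenyl]-3-hydroxypentanoate | COC(=O)C[C@H](CCc1ccc(OCc2ccccc2)c(OC)c1)O | intermediate
6 | methyl (3S)-5-[4-(benzyloxy)-3-methoxyphenyl]-3-[(tert-butyldimethylsilyl)oxy]pentanoate | COC(=O)C[C@H](CCc1ccc(OCc2ccccc2)c(OC)c1)O[Si](C)(C)C(C)(C)C | intermediate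
7 | 1-[(2S)-4-[4-(benzyloxy)-3-methoxyphenyl]-2-[(tert-butyldimethylsilyl)oxy]butyl]cyclopropan-1-ol | OC1(CC1)C[C@H](CCc2ccc(OCc3ccccc3)c(OC)c2)O[Si](C)(C)C(C)(C)C | intermediate
8 | 1-(benzyloxy)-4-bromo-2-methoxybenzene | COc1cc(Br)ccc1OCc1ccccc1 | starting material
9 | [4-(benzyloxy)-3-methoxyphenyl][(5S)-7-[4-(benzyloxy)-3-methoxyphenyl]-5-[(tert-butyldimethylsilyl)oxy]-3-oxoheptyl]palladium, XPhos-ligated (palladium homoenolate; ligand written as a separate component; not isolated) | COc1cc([Pd]CCC(=O)C[C@H](CCc2ccc(OCc3ccccc3)c(OC)c2)O[Si](C)(C)C(C)(C)C)ccc1OCc1ccccc1.CC(C)c1cc(C(C)C)c(-c2ccccc2P(C3CCCCC3)C4CCCCC4)c(C(C)C)c1 | intermediate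
10 | (5S)-1,7-bis[4-(benzyloxy)-3-methoxyphenyl]-5-[(tert-butyldimethylsilyl)oxy]heptan-3-one | COc1cc(CCC(=O)C[C@H](CCc2ccc(OCc3ccccc3)c(OC)c2)O[Si](C)(C)C(C)(C)C)ccc1OCc1ccccc1 | intermediate
11 | (5S)-1,7-bis[4-(benzyloxy)-3-methoxyphenyl]-5-hydroxyheptan-3-one | COc1cc(CCC(=O)C[C@H](CCc2ccc(OCc3ccccc3)c(OC)c2)O)ccc1OCc1ccccc1 | intermediate
12 | (5S)-1,7-bis[4-(benzyloxy)-3-methoxyphenyl]-5-(1-hydroxyethoxy)heptan-3-one, the hemiacetal of 11 and acetaldehyde, present as its samarium alkoxide (drawn as the free hemiacetal; hemiacetal carbon not defined; not isolated) | COc1cc(CCC(=O)C[C@H](CCc2ccc(OCc3ccccc3)c(OC)c2)OC(C)O)ccc1OCc1ccccc1 | intermediate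
13 | (3S,5S)-1,7-bis[4-(benzyloxy)-3-methoxyphenyl]-5-hydroxyheptan-3-yl acetate | COc1cc(CC[C@H](O)C[C@H](CCc2ccc(OCc3ccccc3)c(OC)c2)OC(C)=O)ccc1OCc1ccccc1 | intermediate
14 | (3S,5S)-5-hydroxy-1,7-bis(4-hydroxy-3-methoxyphenyl)heptan-3-yl acetate | COc1cc(CC[C@H](O)C[C@H](CCc2ccc(O)c(OC)c2)OC(C)=O)ccc1O | target

**Step count and risks**

Total steps: 8. Longest linear sequence: 8 steps (1 to 14); aryl bromide 8 enters at step 5.

Steps most likely to fail:

Step 5. The palladium homoenolate may undergo β-hydride elimination faster than reductive elimination, and the carbonate base may trigger elimination of the silyloxy group from the product. The fallback uses normal polarity (aryl nucleophile, C-7 electrophile) and turns the side reaction into the plan. It sets out from cyclopropanol 7: oxidative ring opening with Pd(OAc)2 (cat.), pyridine and O2 in toluene at 80 °C should give the vinyl ketone (5S)-7-[4-(benzyloxy)-3-methoxyphenyl]-5-[(tert-butyldimethylsilyl)oxy]hept-1-en-3-one F1. Rhodium-catalysed conjugate addition of commercial 4-(benzyloxy)-3-methoxyphenylboronic acid ([Rh(cod)OH]2, dioxane/H2O, rt; Hayashi–Miyaura addition) should then form the same C-7–ring B bond, and the fallback comes back to the route at ketone 10.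

Step 7. Hydride transfer within the hemiacetal may be slow relative to retro-aldol cleavage or dehydration of the β-hydroxy ketone, and Tishchenko self-condensation of acetaldehyde may consume the reagent. The fallback separates reduction and acylation and sets out from 11. Hydroxyl-directed anti reduction with Me4NBH(OAc)3 in MeCN/AcOH at −20 °C (Evans–Saksena reduction) should give the C2-symmetric diol (3S,5S)-1,7-bis[4-(benzyloxy)-3-methoxyphenyl]heptane-3,5-diol F2. Trimethyl orthoacetate with catalytic PPTS in CH2Cl2 should convert it into the cyclic orthoester (4S,6S)-4,6-bis{2-[4-(benzyloxy)-3-methoxyphenyl]ethyl}-2-methoxy-2-methyl-1,3-dioxane F3. Mild hydrolysis with aqueous acetic acid opens F3 to a monoacetate; because the diol is C2-symmetric, both modes of opening give the same compound, and the fallback comes back to the route at 13.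

Step 4. The Grignard/titanium reagent may deprotonate the ester α-position with β-elimination of silanolate, or stop at simple addition or reduction products in place of cyclopropanation. The fallback builds the cyclopropanol by carbenoid addition to an enol ether and sets out from ester 6. Amidation with MeNH(OMe)·HCl and iPrMgCl in THF at −20 °C should give the Weinreb amide (3S)-5-[4-(benzyloxy)-3-methoxyphenyl]-3-[(tert-butyldimethylsilyl)oxy]-N-methoxy-N-methylpentanamide F4. MeMgBr in THF at 0 °C should give the methyl ketone (4S)-6-[4-(benzyloxy)-3-methoxyphenyl]-4-[(tert-butyldimethylsilyl)oxy]hexan-2-one F5. Kinetic enolisation and silylation (LDA, TMSCl, THF, −78 °C) should give the silyl enol ether {[(4S)-6-[4-(benzyloxy)-3-methoxyphenyl]-4-[(tert-butyldimethylsilyl)oxy]hex-1-en-2-yl]oxy}trimethylsilane F6. Furukawa-modified Simmons–Smith cyclopropanation (Et2Zn, CH2I2, CH2Cl2, 0 °C) should give the cyclopropyl silyl ether {1-[(2S)-4-[4-(benzyloxy)-3-methoxyphenyl]-2-[(tert-butyldimethylsilyl)oxy]butyl]cyclopropoxy}trimethylsilane F7. K2CO3 in MeOH at 0 °C should remove only the trimethylsilyl group, and the fallback comes back to the route at cyclopropanol 7.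

**Further compounds**

F1 | step 5 | (5S)-7-[4-(benzyloxy)-3-methoxyphenyl]-5-[(tert-butyldimethylsilyl)oxy]hept-1-en-3-one | C=CC(=O)C[C@H](CCc1ccc(OCc2ccccc2)c(OC)c1)O[Si](C)(C)C(C)(C)C
F2 | step 7 | (3S,5S)-1,7-bis[4-(benzyloxy)-3-methoxyphenyl]heptane-3,5-diol | COc1cc(CC[C@H](O)C[C@H](CCc2ccc(OCc3ccccc3)c(OC)c2)O)ccc1OCc1ccccc1
F3 | step 7 | (4S,6S)-4,6-bis{2-[4-(benzyloxy)-3-methoxyphenyl]ethyl}-2-methoxy-2-methyl-1,3-dioxane | COc1cc(CC[C@H]2C[C@H](CCc3ccc(OCc4ccccc4)c(OC)c3)OC(C)(OC)O2)ccc1OCc1ccccc1
F4 | step 4 | (3S)-5-[4-(benzyloxy)-3-methoxyphenyl]-3-[(tert-butyldimethylsilyl)oxy]-N-methoxy-N-methylpentanamide | CON(C)C(=O)C[C@H](CCc1ccc(OCc2ccccc2)c(OC)c1)O[Si](C)(C)C(C)(C)C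
F5 | step 4 | (4S)-6-[4-(benzyloxy)-3-methoxyphenyl]-4-[(tert-butyldimethylsilyl)oxy]hexan-2-one | CC(=O)C[C@H](CCc1ccc(OCc2ccccc2)c(OC)c1)O[Si](C)(C)C(C)(C)C
F6 | step 4 | {[(4S)-6-[4-(benzyloxy)-3-methoxyphenyl]-4-[(tert-butyldimethylsilyl)oxy]hex-1-en-2-yl]oxy}trimethylsilane | C=C(O[Si](C)(C)C)C[C@H](CCc1ccc(OCc2ccccc2)c(OC)c1)O[Si](C)(C)C(C)(C)C
F7 | step 4 | {1-[(2S)-4-[4-(benzyloxy)-3-methoxyphenyl]-2-[(tert-butyldimethylsilyl)oxy]butyl]cyclopropoxy}trimethylsilane | C[Si](C)(C)OC1(CC1)C[C@H](CCc2ccc(OCc3ccccc3)c(OC)c2)O[Si](C)(C)C(C)(C)C
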